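We read this flask at 80 s and at 4.0 h, so we ask how many mean half-lives of E each reading stands from the start.

| setting | ash | cedar | flask |
|---|---|---|---|
| E | 0.40 M | 0.90 M | 0.60 M |
| remark | run made earlier | run made earlier |  |
| time |  |  | 4.0 h |

| run | time / h | Z / % | J / % | E / % |
|---|---|---|---|---|
| ash | 0.333 | 2.8 | 18.5 | 74.0 |
| ash | 0.500 | 4.2 | 21.0 | 64.3 |
| ash | 0.667 | 6.8 | 22.1 | 55.9 |
| ash | 1.00 | 9.7 | 21.7 | 44.8 |
| ash | 1.50 | 12.4 | 16.7 | 32.0 |
| ash | 2.50 | 16.2 | 10.0 | 16.8 |
| ash | 4.00 | 16.8 | 3.4 | 7.8 |
| cedar | 0.333 | 2.9 | 18.2 | 73.5 |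
| cedar | 0.500 | 5.1 | 21.3 | 63.6 |
| cedar | 0.667 | 6.3 | 21.8 | 57.5 |
| cedar | 1.00 | 10.1 | 20.6 | 43.7 |
| cedar | 1.50 | 12.8 | 17.4 | 31.0 |
| cedar | 2.50 | 15.9 | 9.7 | 16.8 |
| cedar | 4.00 | 16.6 | 4.7 | 6.7 |

(readings scatter by 0.5 percentage points)

1. ratio of Z to J at 80 s
2. ratio of Z to J at 4.0 h
3. which of Z and J there is more of at 4.0 h

- what was read earlier has a scatter of 0.5 percentage points, one standard deviation

In the ash and cedar runs, E keeps nearly the same percentage curve at different charges (44.8% and 43.7% at 1.00 h), so we carry one number to the flask at 0.60 M: the mean half-life of E, the half-life of the one exponential that joins the start to the mean of the last readings. It is an average over the whole span and not the time of the first halving, since both runs already read under half at 1.00 h. Our reckoning from the mean of the last readings is: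

mean half-life of E = 4.00 h × ln(2) / ln(100 / mean percent of E left) = 1.06 h

count at the late reading = 3.79

count at the early reading = 0.0210

The late reading lies deep in the tail, where the pooled readings give Z over J of 4.12. The early reading needs two extreme versions, both starting from the pooled ratio at 0.333 h, 0.155. If Z came from J and nothing else, the ratio would start at nothing and grow with time, giving 0.0104 at 80 s. If Z were born beside J at a fixed ratio, the ratio would stay at 0.155. We expect the flask between these two.

The forecast gave 0.01, 4.1 and Z ahead, holding that “Z looks secondary, with little or no direct route from E”.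

The flask gives 0.0898 and 3.62, with Z ahead at 16.4% against J at 4.54%.

    J ⇌ Z (k = 0.00470 min⁻¹)
    2 E → D (k = 2.77 × 10⁻⁵ M⁻¹ min⁻¹)
    E ⇌ J (K = 1.44, k = 0.0155 min⁻¹)
    E ⇌ Z (K = 3.20, k = 0.00131 min⁻¹)
    J → L (k = 0.0239 min⁻¹)

The early ratio lies between our extremes, at 0.0210 of the mean half-life of 1.06 h, when by this reckoning hardly any E has gone. At the start, E's forward rate towards J is 12 times its forward rate towards Z, a selectivity whose inverse is 0.0845, close to that early ratio.

For the neighbouring flask at 0.36 M, the same mean half-life and count of 3.79 leave 7.25% of E at 4.0 h. The computed neighbour holds 7.06%, with ratios 0.0898 and 3.62.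

All runs were generated by integration from invented constants; the scatter is artificial.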